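The numbers of this flask are assumed; the result is computed.

The set-ups below share one charge and differ in how it goes in, and you want the open intermediate left at the end.

in all of them: protic impurity 2.00 mM; free catalyst 0.076 mol%; second catalyst 2 mol%; added ligand 0.19 mM
- east: starting material 0.0020 M; reagent 3.00 equiv (fed, over 1.50 min); time 1.5 min; a stirred flask in which reagent is dosed at a steady rate over 1.50 min without added volume, worked up at 1.5 min
- north-west: starting material 0.0020 M (fed, over 1.50 min); reagent 3.00 equiv; time 1.5 min; all but starting material at the start; starting material goes in evenly over 1.50 min, the run ends at 1.5 min
- north-east: starting material 0.0020 M; reagent 3.00 equiv; time 1.5 min; a closed flask charged with all of it at once and left for 1.5 min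
- west: starting material 0.0020 M; reagent 3.00 equiv; a single well-mixed tank run continuously and read at steady state, 1.5 min in it on average

    starting material + free catalyst → free catalyst + open intermediate (k1 = 20000 M⁻¹ s⁻¹)
    second catalyst + open intermediate ⇌ catalyst intermediate (K2 = 33.6 M⁻¹, k2 = 2840 M⁻¹ s⁻¹)
    reagent + catalyst intermediate → second catalyst + product (k3 = 1110 M⁻¹ s⁻¹)
    starting material + protic impurity → quenched substrate (k4 = 6.39 M⁻¹ s⁻¹)
    second catalyst + added ligand ⇌ idle complex (K5 = 460 M⁻¹, k5 = 120 M⁻¹ s⁻¹)

- the stated concentrations are those of everything mixed, before any reaction; amounts are the same in each set-up
- the feed brings no volume worth counting
- run time (east): 1.5 min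

1. the set-up with the highest amount of open intermediate at the outlet or at the end, in percent of the starting material put in ("none" if the first two lie within 2 percentage points) (east / north-west / north-east / west / none)
2. amount of open intermediate at the outlet or at the end, in percent of the starting material put in, east
3. amount of open intermediate at the outlet or at the end, in percent of the starting material put in, north-west
4. amount of open intermediate at the outlet or at the end, in percent of the starting material put in, north-east
5. amount of open intermediate at the outlet or at the end, in percent of the starting material put in, west

Draw the curve for north-east, where the whole charge goes in at once, in fractions of the charge. Free catalyst comes back unchanged from step 1, so it gives starting material a steady constant of 0.0304 s⁻¹, and the curve starts with that slope. Protic impurity adds 0.0128 s⁻¹ at first, so starting material leaves at 0.0432 s⁻¹. That gives a first share of 70.4% to open intermediate. The impurity is charged mol for mol with starting material, so I reckon it ends near that fraction of its charge. At its mean level the share becomes 73.6%, which caps the curve, and I reckon a quarter of the charge goes to quenched substrate.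

Now the way out. Second catalyst, 92.0% of it free at equilibrium with added ligand, takes open intermediate forward at 0.104 s⁻¹. But catalyst intermediate falls back at 84.5 s⁻¹ and goes on with reagent at a slower 6.66 s⁻¹, so 7.30% of the passages end in product. Multiplied, these give 0.007630 s⁻¹: this is the drain constant, the pseudo-first-order rate constant with which open intermediate becomes product, forward rate times the share that passes on.

With a for the loss of starting material, kept at its first value, d for the drain, and reagent held at its charge, the integral gives the fraction at time t as share·a/(a − d)·(e^(−dt) − e^(−at)). The knee comes where making equals draining, at 0.813 min, with the curve at 50.7%. After it the curve bends down toward a fall with a half-life of 1.51 min, and at 1.5 min it stands at 43.2%, my figure for north-east. The drain goes nearly in step with reagent. In east reagent climbs from zero over the run, so the integrated drain there is 0.343 against 0.687, and I put east above north-east. North-west and west I leave unreckoned for now.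

The forecast names east as best, with 54% there, 43.5% in north-west, 45% in north-east and 36% in west, on the words “Dosing the reagent starves that drain early on”, and its north-east stands above my 43.2%.

The simulation gives 53.4% in east, 41.4% in north-west, 44.6% in north-east and 36.0% in west, so east is best. North-east ended with 26.8% as product, and my figure lies 1.4 percentage points below the simulated one. Now put the drain constant to work in west, the tank. Starting material there reads 4.29 × 10⁻⁴ M, or 21.5% of the charge. Over the average 1.5 min that makes 58.8% of the charge, and dividing by one plus the drain over that time, 0.687, gives 34.9%, where the tank reads 36.0%.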